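**Retrosynthetic overview**

1. Numbering used throughout: the ring is C1 (CH2), C2=C3 (C3 bears C20H2OH), C4, C5, C6=C7(Me), C8, C9, C10=C11(Me), C12, C13, C14 (stereocentre); the side chain is C15(Me)=C16–C17–C18=C19Me2. Last disconnections: silyl ether cleavage, then the side chain is attached at C14 by a stereoretentive Zweifel olefination of a macrocyclic C14 boronic ester.
2. Key disconnection C1–C2: the only ring (14-membered carbocycle) is closed in one flask by enantioselective diboration of a terminal C14=C1 olefin and Suzuki–Miyaura coupling of the primary C1–B bond with a (Z)-alkenyl bromide at C2.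
3. Enabling feature: ring methylene C1 lies between sp2 carbon C2 of the ring olefin C2=C3 and the lone stereocentre C14, which carries an sp2 substituent (C15). The C14–C1 pair is therefore a 1-alkene in disguise; a boron at C14 activates the C1–B bond for ring closure and later becomes the side chain.
4. The achiral open-chain precursor is built linearly by three stereodefining carbometalations: carbocupration of propyne (C10=C11, Z), zirconium-catalysed methylalumination (C6=C7, E) and copper-catalysed anti-carbomagnesiation of propargyl alcohol with bromination (C2=C3).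
5. The side-chain reagent, a (Z)-2-iodoalkene, comes from a Stork–Zhao olefination; the Zweifel step inverts its geometry to the required E olefin.

Key step: step 8

Assumption: of the two available antipodes of the TADDOL-derived phosphonite ligand, the one that gives the (S)-1,2-bis(boronate) from a 1-alkene is used; the sense of induction would be confirmed by oxidation of a sample to the 1,2-diol.

**Step 1**
Reactants: 1 but-3-en-1-ylmagnesium bromide; 2 propyne; 3 oxirane
Product: 6 (3Z)-4-methylocta-3,7-dien-1-ol, via but-3-enylcopper 4 (not isolated), via alkenylcopper 5 (not isolated)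
Conditions: CuBr·SMe2 (1 equiv), Et2O/THF/Me2S, −45 °C; 2, −25 °C; then lithium pent-1-ynide, HMPA, 3, −78 → −20 °C; aq NH4Cl
Reagents that add atoms: none
Why: Normant carbocupration adds the butenyl group and copper syn across propyne (butenyl on the internal carbon), which fixes the Z geometry of C10=C11; the alkenylcopper, as a mixed cuprate, should open oxirane with retention.

**Step 2**
Reactants: 6 (3Z)-4-methylocta-3,7-dien-1-ol
Product: 7 (5Z)-8-iodo-5-methylocta-1,5-diene
Conditions: I2, PPh3, imidazole, CH2Cl2, 0 °C → rt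
Reagents that add atoms: iodine ([I][I])
Why: Appel-type iodination of a primary alcohol; the olefins are not touched.

**Step 3**
Reactants: 7 (5Z)-8-iodo-5-methylocta-1,5-diene
Product: 8 (5Z)-6-methyldeca-5,9-dien-1-yne
Conditions: lithium acetylide·ethylenediamine, DMSO, 10 °C → rt
Reagents that add atoms: lithium acetylide–ethylenediamine complex ([Li]C#C.NCCN)
Why: Displacement of a primary iodide by acetylide in a dipolar aprotic solvent should give the terminal alkyne without affecting the Z olefin.

**Step 4**
Reactants: 8 (5Z)-6-methyldeca-5,9-dien-1-yne; 3 oxirane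
Product: 11 (3E,7Z)-4,8-dimethyldodeca-3,7,11-trien-1-ol, via alkenylalane 9 (not isolated), via lithium alanate 10 (not isolated)
Conditions: Me3Al, Cp2ZrCl2 (cat.), CH2Cl2, 0 °C → rt; then n-BuLi, hexane/THF, −78 °C; 3, −78 °C → rt
Reagents that add atoms: trimethylaluminium (C[Al](C)C)
Why: Negishi zirconium-catalysed methylalumination adds Me and Al syn to the terminal alkyne (Me on the internal carbon), which sets C6=C7 as E; the alanate should open oxirane with retention, and the isolated olefins react far more slowly than the alkyne.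

**Step 5**
Reactants: 11 (3E,7Z)-4,8-dimethyldodeca-3,7,11-trien-1-ol
Product: 12 (5Z,9E)-12-bromo-5,9-dimethyldodeca-1,5,9-triene
Conditions: CBr4, PPh3, CH2Cl2, 0 °C
Reagents that add atoms: tetrabromomethane (BrC(Br)(Br)Br)
Why: Appel bromination of a primary homoallylic alcohol under neutral conditions.

**Step 6**
Reactants: 12 (5Z,9E)-12-bromo-5,9-dimethyldodeca-1,5,9-triene; 13 prop-2-yn-1-ol
Product: 17 (2Z)-3-bromo-2-[(3E,7Z)-4,8-dimethyldodeca-3,7,11-trien-1-yl]prop-2-en-1-ol, via Grignard reagent 14 (not isolated), via bromomagnesium propynolate 15 (not isolated), via cyclic alkenylmagnesium alkoxide 16 (not isolated)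
Conditions: 12, Mg, THF, rt; 13, EtMgBr, THF, 0 °C; combine with CuI (15 mol%), Et2O/THF, −10 °C → rt; then NBS, −40 → 0 °C
Reagents that add atoms: N-bromosuccinimide (O=C1CCC(=O)N1Br)
Why: Copper-catalysed anti-carbomagnesiation of the propargylic magnesium alkoxide puts the alkyl group on the carbon next to CH2O and leaves magnesium, chelated by the alkoxide, cis to CH2O; bromination with retention should give the alkenyl bromide with Br cis to CH2OH.

**Step 7**
Reactants: 17 (2Z)-3-bromo-2-[(3E,7Z)-4,8-dimethyldodeca-3,7,11-trien-1-yl]prop-2-en-1-ol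
Product: 18 {[(2Z)-3-bromo-2-[(3E,7Z)-4,8-dimethyldodeca-3,7,11-trien-1-yl]prop-2-en-1-yl]oxy}tri(propan-2-yl)silane
Conditions: TIPSCl, imidazole, DMF, rt
Reagents that add atoms: chlorotri(propan-2-yl)silane (CC(C)[Si](Cl)(C(C)C)C(C)C)
Why: Silylation of the primary allylic alcohol; the TIPS ether should withstand aqueous KOH at 70 °C, organolithium reagents and NaOMe in the later steps.

**Step 8**
Reactants: 18 {[(2Z)-3-bromo-2-[(3E,7Z)-4,8-dimethyldodeca-3,7,11-trien-1-yl]prop-2-en-1-yl]oxy}tri(propan-2-yl)silane
Product: 20 2-[(1R,3Z,7E,11Z)-8,12-dimethyl-4-({[tri(propan-2-yl)silyl]oxy}methyl)cyclotetradeca-3,7,11-trien-1-yl]-4,4,5,5-tetramethyl-1,3,2-dioxaborolane, via bis(boronate) 19 (not isolated)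
Conditions: B2pin2, Pt(dba)3 (3 mol%), 3,5-diethylphenyl-TADDOL phenylphosphonite (6 mol%, antipode as assumed), THF, 60 °C; then slow addition to Pd(OAc)2 (10 mol%), RuPhos (10 mol%), KOH, THF/H2O 10:1, 70 °C, final 2 mM
Reagents that add atoms: bis(pinacolato)diboron (CC1(C)OB(OC1(C)C)B1OC(C)(C)C(C)(C)O1)
Why: Platinum-catalysed enantioselective syn-diboration of the terminal C14=C1 olefin (B–B oxidative addition, olefin insertion, C–B reductive elimination) should give the (S)-vicinal bis(boronate) 19, whose primary C1–B bond alone transmetalates to the alkenylpalladium formed from the alkenyl bromide, so that C(sp3)–C(sp2) reductive elimination forms C1–C2. The closest known reaction types are the one-flask diboration/cross-coupling of 1-alkenes with alkenyl bromides and the B-alkyl Suzuki–Miyaura macrocyclisation. The 14-membered ring closes by intramolecular transmetalation to a 15-membered palladacycle followed by reductive elimination, an endo-type macrocyclisation that slow addition at high dilution should favour over oligomerisation. The C14 stereocentre is set in the diboration by the chiral phosphonite on platinum and is not touched by the coupling, which leaves it as a C–B bond (the descriptor changes from S in 19 to R in 20 only because the substituent priorities change). The step needs diboration of the single monosubstituted olefin, which the bulky catalyst secures because trisubstituted olefins are inert to it, and coupling at C1 rather than C14, which the neighbouring C14 boronate secures by accelerating transmetalation of the primary C–B bond. The alkenyl bromide couples with retention, so C1 ends cis to the CH2O group on C2=C3.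

**Step 9**
Reactants: 21 4-methylpent-3-en-1-ol
Product: 22 4-methylpent-3-enal
Conditions: Dess–Martin periodinane, NaHCO3, CH2Cl2, 0 °C; used crude
Reagents that add atoms: none
Why: Buffered Dess–Martin oxidation should give the β,γ-unsaturated aldehyde without migration of the olefin into conjugation.

**Step 10**
Reactants: 22 4-methylpent-3-enal
Product: 23 (2Z)-2-iodo-6-methylhepta-2,5-diene
Conditions: EtPPh3I, n-BuLi, THF, rt; I2, −78 °C; NaHMDS, −20 °C; then 22, −78 → −20 °C
Reagents that add atoms: ethyltriphenylphosphonium iodide (CC[P+](c1ccccc1)(c1ccccc1)c1ccccc1.[I-]); iodine ([I][I])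
Why: Stork–Zhao olefination with the α-iodoethylidene ylide should give mainly the (Z)-2-iodoalkene, with iodine cis to the chain.

**Step 11**
Reactants: 20 macrocyclic boronic ester; 23 (2Z)-2-iodo-6-methylhepta-2,5-diene
Product: 27 {[(1Z,4R,7Z,11E)-7,11-dimethyl-4-[(2E)-6-methylhepta-2,5-dien-2-yl]cyclotetradeca-1,7,11-trien-1-yl]methoxy}tri(propan-2-yl)silane, via alkenyllithium 24 (not isolated), via boronate complex 25 (not isolated), via iodoboronic ester 26 (not isolated)
Conditions: 23, t-BuLi (2 equiv), Et2O/THF, −78 °C; 20, −78 → 0 °C; I2, THF, −78 °C; NaOMe, MeOH, −78 °C → rt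
Reagents that add atoms: none
Why: Zweifel olefination: the alkenyllithium (formed with retention) adds to boron, iodine triggers 1,2-migration of C14 with retention at the stereocentre, and anti-elimination of boron and iodide inverts the alkene geometry, so the Z iodide should give the E side-chain olefin.

**Step 12**
Reactants: 27 TIPS ether
Product: 28 [(1Z,4R,7Z,11E)-7,11-dimethyl-4-[(2E)-6-methylhepta-2,5-dien-2-yl]cyclotetradeca-1,7,11-trien-1-yl]methanol
Conditions: TBAF, THF, rt
Reagents that add atoms: none
Why: Fluoride cleavage of the silyl ether should free the allylic alcohol without touching the olefins or the stereocentre.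

**Compound list**

1 | but-3-en-1-ylmagnesium bromide | C=CCC[Mg]Br | starting material
2 | propyne | CC#C | starting material
3 | oxirane | C1CO1 | starting material
4 | but-3-en-1-ylcopper (MgBr2 complex) | C=CCC[Cu] | intermediate (not isolated)
5 | [(1Z)-2-methylhexa-1,5-dien-1-yl]copper | [Cu]/C=C(/C)CCC=C | intermediate (not isolated)
6 | (3Z)-4-methylocta-3,7-dien-1-ol | OCC/C=C(/C)CCC=C | intermediate
7 | (5Z)-8-iodo-5-methylocta-1,5-diene | ICC/C=C(/C)CCC=C | intermediate
8 | (5Z)-6-methyldeca-5,9-dien-1-yne | C#CCC/C=C(/C)CCC=C | intermediate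
9 | [(1E,5Z)-2,6-dimethyldeca-1,5,9-trien-1-yl]dimethylalane | C[Al](C)/C=C(\C)CC/C=C(/C)CCC=C | intermediate (not isolated)
10 | lithium butyl[(1E,5Z)-2,6-dimethyldeca-1,5,9-trien-1-yl]dimethylalanate | [Li+].CCCC[Al-](C)(C)/C=C(\C)CC/C=C(/C)CCC=C | intermediate (not isolated)
11 | (3E,7Z)-4,8-dimethyldodeca-3,7,11-trien-1-ol | OCC/C=C(\C)CC/C=C(/C)CCC=C | intermediate
12 | (5Z,9E)-12-bromo-5,9-dimethyldodeca-1,5,9-triene | BrCC/C=C(\C)CC/C=C(/C)CCC=C | intermediate
13 | prop-2-yn-1-ol | C#CCO | starting material
14 | [(3E,7Z)-4,8-dimethyldodeca-3,7,11-trien-1-yl]magnesium bromide | Br[Mg]CC/C=C(\C)CC/C=C(/C)CCC=C | intermediate (not isolated)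
15 | bromomagnesium prop-2-yn-1-olate | C#CCO[Mg]Br | intermediate (not isolated)
16 | cyclic alkenylmagnesium alkoxide (five-membered ring, Mg bonded to O and to C2; chain on C3) | [Mg]1OCC(CC/C=C(\C)CC/C=C(/C)CCC=C)=C1 | intermediate (not isolated)
17 | (2Z)-3-bromo-2-[(3E,7Z)-4,8-dimethyldodeca-3,7,11-trien-1-yl]prop-2-en-1-ol | Br/C=C(\CO)CC/C=C(\C)CC/C=C(/C)CCC=C | intermediate
18 | {[(2Z)-3-bromo-2-[(3E,7Z)-4,8-dimethyldodeca-3,7,11-trien-1-yl]prop-2-en-1-yl]oxy}tri(propan-2-yl)silane | Br/C=C(\CO[Si](C(C)C)(C(C)C)C(C)C)CC/C=C(\C)CC/C=C(/C)CCC=C | intermediate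
19 | 2,2'-[(2S,5Z,9E,13Z)-14-bromo-5,9-dimethyl-13-({[tri(propan-2-yl)silyl]oxy}methyl)tetradeca-5,9,13-triene-1,2-diyl]bis(4,4,5,5-tetramethyl-1,3,2-dioxaborolane) | Br/C=C(\CO[Si](C(C)C)(C(C)C)C(C)C)CC/C=C(\C)CC/C=C(/C)CC[C@@H](B1OC(C)(C)C(C)(C)O1)CB1OC(C)(C)C(C)(C)O1 | intermediate (not isolated)
20 | 2-[(1R,3Z,7E,11Z)-8,12-dimethyl-4-({[tri(propan-2-yl)silyl]oxy}methyl)cyclotetradeca-3,7,11-trien-1-yl]-4,4,5,5-tetramethyl-1,3,2-dioxaborolane | CC1(C)OB(OC1(C)C)[C@H]2C/C=C(\CO[Si](C(C)C)(C(C)C)C(C)C)CC/C=C(\C)CC/C=C(/C)CC2 | intermediate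
21 | 4-methylpent-3-en-1-ol | CC(C)=CCCO | starting material
22 | 4-methylpent-3-enal | CC(C)=CCC=O | intermediate
23 | (2Z)-2-iodo-6-methylhepta-2,5-diene | CC(C)=CC/C=C(/C)I | intermediate
24 | [(2E)-6-methylhepta-2,5-dien-2-yl]lithium (Li cis to the chain) | CC(C)=CC/C=C(/C)[Li] | intermediate (not isolated)
25 | lithium boronate complex of 20 with 24 | [Li+].CC(C)=CC/C=C(/C)[B-]1(OC(C)(C)C(C)(C)O1)[C@H]2C/C=C(\CO[Si](C(C)C)(C(C)C)C(C)C)CC/C=C(\C)CC/C=C(/C)CC2 | intermediate (not isolated)
26 | β-iodoalkylboronic ester (C14 as in 20; C15/C16 as the two anti-adducts) | CC(C)=CCC(I)C(C)(B1OC(C)(C)C(C)(C)O1)[C@H]2C/C=C(\CO[Si](C(C)C)(C(C)C)C(C)C)CC/C=C(\C)CC/C=C(/C)CC2 | intermediate (not isolated)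
27 | {[(1Z,4R,7Z,11E)-7,11-dimethyl-4-[(2E)-6-methylhepta-2,5-dien-2-yl]cyclotetradeca-1,7,11-trien-1-yl]methoxy}tri(propan-2-yl)silane | CC(C)=CC/C=C(\C)[C@H]1C/C=C(\CO[Si](C(C)C)(C(C)C)C(C)C)CC/C=C(\C)CC/C=C(/C)CC1 | intermediate
28 | [(1Z,4R,7Z,11E)-7,11-dimethyl-4-[(2E)-6-methylhepta-2,5-dien-2-yl]cyclotetradeca-1,7,11-trien-1-yl]methanol | CC(C)=CC/C=C(\C)[C@H]1C/C=C(\CO)CC/C=C(\C)CC/C=C(/C)CC1 | target

**Step count**

Total: 12 steps. Longest linear sequence: 10 steps (steps 1–8, 11, 12).

**Steps most likely to fail**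

1. Step 8. The ring-closing mode of the bis(boronate) coupling is the least precedented element. Oligomerisation or protodeboronation may outrun ring closure, and the alkenyl bromide may intercept the platinum catalyst during diboration. The fallback makes C1–C2 intermolecularly by the same diboration/cross-coupling and closes the ring at C5–C6 by a classical 9-BBN B-alkyl Suzuki–Miyaura macrocyclisation. It sets out from alkyne 8 and propargyl alcohol 13 and comes back at 27. Compound 8 is C-silylated (n-BuLi, Me3SiCl) to the trimethylsilyl alkyne F1. Compound 13 is carbomagnesiated with vinylmagnesium bromide and CuI and brominated with NBS to (2Z)-2-(bromomethylidene)but-3-en-1-ol F2, which is silylated to its TIPS ether F3. Diboration of the terminal olefin of F1 under the conditions of step 8 gives the (S)-bis(boronate) F4, which is coupled in the same flask with F3 (Pd(OAc)2, RuPhos, KOH) to the open-chain secondary boronic ester F5. Zweifel olefination with the alkenyllithium from 23, as in step 11, gives the side-chain-bearing silyl alkyne F6. K2CO3 in MeOH frees the terminal alkyne F7. Methylalumination (Me3Al, Cp2ZrCl2) and iodinolysis give the (E)-alkenyl iodide F8. 9-BBN adds to the terminal vinyl group of the 1,3-diene to give the B-alkyl borane F9, which is cyclised with Pd(dppf)Cl2, AsPh3 and Cs2CO3 in DMF/THF/H2O at high dilution to 27.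

2. Step 11. Formation of the boronate complex from the hindered secondary boronic ester and the α-branched alkenyllithium may be incomplete, and the geometry of 24 may erode before it is trapped. The fallback builds the side chain in two separate carbon–carbon bond formations; it sets out from 20 and comes back at 27. Compound 20 is treated with α-lithiated vinyl N,N-diisopropylcarbamate and then I2/NaOMe, a 1,2-migration with retention at C14, to give the enol carbamate F10. Elimination with LDA gives the macrocyclic terminal alkyne F11. Zirconium-catalysed methylalumination (Me3Al, Cp2ZrCl2) gives the (E)-alkenylalane F12, which is coupled with prenyl bromide under Pd(PPh3)4 to 27.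

3. Step 6. The carbomagnesiation may stall when the Grignard reagent is the limiting partner, and the alkenylmagnesium may be protonated before it is brominated. The fallback replaces carbometalation by carbonyl olefination; it sets out from Grignard reagent 14 (made from 12) and comes back at 18. Compound 14 is acylated with N-methoxy-N-methyl-2-{[tri(propan-2-yl)silyl]oxy}acetamide to the silyloxymethyl ketone F13. Wittig bromomethylenation (Ph3PCH2Br bromide, KOt-Bu, THF, −78 °C) should give 18 together with its (E)-isomer, which would have to be removed by chromatography.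

**Further compounds**

F1 | step 8 | trimethyl[(5Z)-6-methyldeca-5,9-dien-1-yn-1-yl]silane | C[Si](C)(C)C#CCC/C=C(/C)CCC=C
F2 | step 8 | (2Z)-2-(bromomethylidene)but-3-en-1-ol | Br/C=C(\CO)C=C
F3 | step 8 | {[(2Z)-2-(bromomethylidene)but-3-en-1-yl]oxy}tri(propan-2-yl)silane | Br/C=C(\CO[Si](C(C)C)(C(C)C)C(C)C)C=C
F4 | step 8 | (S)-vicinal bis(pinacol boronate) from the terminal olefin of F1 | C[Si](C)(C)C#CCC/C=C(/C)CC[C@@H](B1OC(C)(C)C(C)(C)O1)CB1OC(C)(C)C(C)(C)O1
F5 | step 8 | open-chain (R)-secondary pinacol boronate with C1–C2 formed (silyl alkyne and bromide-free diene ends) | C[Si](C)(C)C#CCC/C=C(/C)CC[C@@H](B1OC(C)(C)C(C)(C)O1)C/C=C(\CO[Si](C(C)C)(C(C)C)C(C)C)C=C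
F6 | step 8 | open-chain (R)-silyl alkyne carrying the (E)-side chain at C14 | C[Si](C)(C)C#CCC/C=C(/C)CC[C@@H](/C(C)=C/CC=C(C)C)C/C=C(\CO[Si](C(C)C)(C(C)C)C(C)C)C=C
F7 | step 8 | open-chain (R)-terminal alkyne | C#CCC/C=C(/C)CC[C@@H](/C(C)=C/CC=C(C)C)C/C=C(\CO[Si](C(C)C)(C(C)C)C(C)C)C=C
F8 | step 8 | open-chain (R)-(E)-alkenyl iodide with terminal 1,3-diene | I/C=C(\C)CC/C=C(/C)CC[C@@H](/C(C)=C/CC=C(C)C)C/C=C(\CO[Si](C(C)C)(C(C)C)C(C)C)C=C
F9 | step 8 | B-alkyl-9-borabicyclo[3.3.1]nonane from F8 (boron on C5) | I/C=C(\C)CC/C=C(/C)CC[C@@H](/C(C)=C/CC=C(C)C)C/C=C(\CO[Si](C(C)C)(C(C)C)C(C)C)CCB1C2CCCC1CCC2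
F10 | step 11 | macrocyclic 1-substituted vinyl N,N-diisopropylcarbamate (C14 R) | C=C(OC(=O)N(C(C)C)C(C)C)[C@H]1C/C=C(\CO[Si](C(C)C)(C(C)C)C(C)C)CC/C=C(\C)CC/C=C(/C)CC1
F11 | step 11 | macrocyclic terminal alkyne (ethynyl at C14, R) | C#C[C@H]1C/C=C(\CO[Si](C(C)C)(C(C)C)C(C)C)CC/C=C(\C)CC/C=C(/C)CC1
F12 | step 11 | macrocyclic (E)-2-methylalkenyl(dimethyl)alane | C[Al](C)/C=C(\C)[C@H]1C/C=C(\CO[Si](C(C)C)(C(C)C)C(C)C)CC/C=C(\C)CC/C=C(/C)CC1
F13 | step 6 | (5E,9Z)-6,10-dimethyl-1-{[tri(propan-2-yl)silyl]oxy}tetradeca-5,9,13-trien-2-one | CC(C)[Si](C(C)C)(C(C)C)OCC(=O)CC/C=C(\C)CC/C=C(/C)CCC=C
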